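## Structural features

The target is a 4-hydroxy-5-methylcoumarin whose C3' is bonded to C1 of a cis-fused 1,4a,5,6,7,7a-hexahydrocyclopenta[c]pyran (C1, O2, C3, C4, C4a, C5, C6, C7, C7a; primed numbers are coumarin atoms). The dihydropyran contains the enol ether O2–C3=C4, with a 3-methylbut-2-enoyl group on C3 and a methyl group on C4. There are four stereocentres, C1–C7a–C7 contiguous and C4a next to C7a, with configuration (1R,4aS,7S,7aR). This means a cis ring fusion, the C7 methyl trans to C1 on the cyclopentane, and the coumarin on the convex face of the pyran, trans to C7. Three groups are fragile: the cross-conjugated 2-alkoxy dienone (Nazarov-prone under acid, a Michael acceptor and a chromophore), the C1–O2 bond (benzylic to a 4-hydroxycoumarin, able to ionize), and the acidic 4-OH. The real difficulty is the stereocontrolled assembly of the cyclopentane-fused pyran next to a doubly ortho-substituted heteroaryl, in an order that keeps the dienone away from light and Lewis acids. The key step exploits the 1,4-relation of C1 and C4 across the C7a–C4a bond: C1 sits on a carbon with a vinylogous oxygen donor (O on C4'), and C4 is alpha to the carbonyl-level C3. A temporary C1–C4 bond is therefore a donor–acceptor cyclobutane bond, and the cyclobutane C1–C7a–C4a–C4 fused to the cyclopentane is the [2+2] adduct of a hepta-1,6-diene.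

## Logic of the disconnections

16 to 15: the O–CH2 bond of the ether on the coumarin 4-oxygen is cut. A free 4-hydroxyl makes C1–O2 labile and would interfere with every organometallic step, so it is unmasked last. The forward cleavage must use neither acid, Lewis acid nor soft nucleophile, which is why a fluoride-labile group is carried.

15 to 14: the bond between the acyl carbon and the alkenyl CH is cut. The dienone is the most sensitive group, so it is made after the photochemical and Lewis-acid steps. The forward step must add an alkenylmagnesium reagent once, and to the amide rather than the lactone.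

14 to 13: the amide C–N bond is exchanged for the ester C–O bond. The ester is what the ring expansion delivers. The forward aminolysis must leave the coumarin lactone alone.

13 to 12: C1–O2 is cut and C1–C4 is reconnected. This turns the pyran into a cyclobutane that a cycloaddition can make, and removes the need to control C1 and C4 earlier. The forward step must break only the donor–acceptor bond, close through oxygen, and place the coumarin trans to C7.

12 to 11: C4a–C7a and C1–C4 are cut. Two rings and four stereocentres fall back to an acyclic 1,6-diene with one stereocentre. The forward step needs 5-exo regiochemistry and face selectivity relative to C7.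

11 to 6 and 10: the C4=C4a alkene (target numbering) is cut by a Wittig disconnection. This separates the ketoester terminus from the chiral chain. The forward step needs a stabilized, alpha-branched ylide to react with an aliphatic aldehyde.

10 to 7, through 9 and 8: the P–C and C–Br bonds are cut, back to a commercial ketoester. The forward steps need alpha-bromination on the only enolizable side and clean quaternization at a secondary carbon.

6 to 5: the aldehyde carbon is traced to a trisubstituted alkene by retro-ozonolysis, so that a chiral-pool diene supplies C5, C6, C7 and its methyl. The forward step must cleave the electron-rich alkene and spare the conjugated one.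

5 to 3 and 4: the C3'–C1 bond is cut by a Heck disconnection, leaving an iodocoumarin and a terminal alkene. The forward step must not move the alkene toward the allylic stereocentre.

3 to 2: the O–CH2 bond of the protecting group is cut. The forward alkylation must take place at O-4, not at the lactone oxygen.

2 to 1: the C3'–I bond is cut. The enolic C3' is the most nucleophilic position, so the demand is only for mono-iodination.

## Other disconnections considered

Alternative 1: The pyran is cut at C1–C7a and O2–C3, giving 4-methoxy-5-methyl-2-oxo-2H-chromene-3-carbaldehyde A1 and the cyclopentenyl diene A2 (C7a=C4a–C4=C3, with the masked acyl group as a silyloxyalkynyl substituent on C3). In the forward key step, Lewis-acid-bound A1 would add as heterodienophile to A2 and close the ring as the 3,6-dihydro-2H-pyran A3.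
- In its favour: the two halves are joined at the centre of the molecule, the pyran oxygen comes from the aldehyde, and C1 and C7a would be set together with the C7 methyl directing the face.
- Against it: A1 is a vinylogous formate and a weak electrophile, and a Lewis acid strong enough to activate it also threatens the methyl enol ether and invites Prins or ene pathways. A3 has its alkene at C4=C4a, so C4a is not a stereocentre and must be made later by moving the alkene to C3=C4, with an uncertain facial outcome. The C3 centre is made only to be destroyed. Unmasking the dienone needs a Meyer–Schuster rearrangement, which is acid-mediated. A2 needs its own enantioselective synthesis.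
- Comparison: on structure, Alternative 1 is the better plan for convergence. It is weaker at C4a, which the chosen plan fixes by ring strain. On mechanism, it is a single polar step that depends on matched electronics, whereas the chosen plan uses a polarity-insensitive triplet C–C bond formation and then an intramolecular ionic C–O closure. On step economy, its key step makes two bonds and one ring against two bonds and two rings, and the desilylation, rearrangement, transposition and demethylation that follow make it no shorter.

Alternative 2: No ring is cut. The C3–acyl and acyl–CH bonds are disconnected to the ketene acetal triflate A4, carbon monoxide A5 and tributyl(2-methylprop-1-en-1-yl)stannane A6. In the forward key step, Pd(PPh3)4 would insert into the C3–OTf bond, A5 would insert, and A6 would transfer its alkenyl group to give the 4-O-methyl ether A7.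
- In its favour: the dienone appears in the last carbon–carbon bond-forming step under neutral conditions, and the three ring stereocentres are already in place in the lactone A8 from which A4 would be made.
- Against it: it builds none of the bicycle, so A8 still has to come from another strategy. Lactone-derived ketene acetal triflates are hydrolytically delicate. Direct coupling without A5 insertion can compete. A7 still needs its methyl ether removed in the presence of the dienone.
- Comparison: on structure, it is the equal of the chosen plan in deferring the dienone. It is the better of the two for the acylation itself, which is one catalytic step against amide formation plus Grignard addition, and brings no organomagnesium reagent near the coumarin lactone. On mechanism it is organometallic and stereochemically silent. On step economy it only wins if A8 is short to make, and the chosen plan gets the equivalent C3 carboxyl group as a by-product of ring formation.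

Alternative 3: O2 is removed by a retro oxygen insertion, and the resulting cyclopentenone is cut at C4a–C7a and at both bonds to the carbonyl carbon, giving the enyne A9 and A5. In the forward key step, Co2(CO)8 would mediate a Pauson–Khand cyclization of A9 to the bicyclo[3.3.0]octenone A10.
- In its favour: the Pauson–Khand reaction of 1,6-enynes is a dependable diquinane synthesis, A9 is reachable by the same Heck logic, and the E-alkene would transfer its geometry stereospecifically to the C1/C7a relation.
- Against it: 1,2-disubstituted aryl alkenes are sluggish Pauson–Khand partners. A10 has the alkene at C4=C4a, so C4a must be set later by a face-selective reduction. The oxygen must be inserted by a Baeyer–Villiger reaction whose regiochemistry (C1 against vinyl migration, with epoxidation competing) is not assured, given an electron-poor aryl on C1. Oxidation and reduction would only reach A8, so the whole of Alternative 2 must follow.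
- Comparison: on structure, it is the better plan for C1, which is set stereospecifically where the chosen plan relies on least-motion closure and equilibration. It is weaker at C4a. On mechanism, both plans use a C7-controlled cyclization of the same chain onto the alkenylcoumarin, but here the second ring must be expanded oxidatively, where the cyclobutane expands by isomerization. On step economy it is clearly longer after the key step.

Key step: step 8

Remarks on the chemistry, one line each:
- Assumption: 1, the S enantiomer 4 and 7 are taken as commercial.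
- The configurations were checked: S-configured 4 maps onto C7 (S), which stays S in 5, 6 and 11; 12 is (1R,2S,5S,6R,7S) in bicyclo numbering; 13 to 16 are (1R,4aS,7S,7aR). No configuration needed correction.
- Design change to the precursor: the 4-O-methyl group is replaced by 2-(trimethylsilyl)ethyl. A nucleophilic demethylation next to the dienone would need heat or thiolates, whereas fluoride removes the silylethyl group at 0 °C. The skeleton and the bonds of the key step are unchanged.
- The 2-oxo-3-enoate is itself a triplet acceptor. This is harmless because excitation of either alkene leads to the same 1,4-diradical.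
- 12 is drawn as the diastereomer from stereoretentive closure; epimers at its C6 and C7 (target C4 and C1) serve equally.

Step 1
Reactants: 1 4-hydroxy-5-methyl-2H-chromen-2-one (4-hydroxy-5-methylcoumarin)
Product: 2 4-hydroxy-3-iodo-5-methyl-2H-chromen-2-one
Conditions: NIS (1.05 equiv), MeCN, 0 °C → rt
Reagents that add atoms: N-iodosuccinimide, O=C1CCC(=O)N1I
Why: Electrophilic iodination of an enol: C3' of the cyclic beta-keto ester enol is by far the most nucleophilic carbon, so one equivalent of reagent should iodinate there only.

Step 2
Reactants: 2 4-hydroxy-3-iodo-5-methyl-2H-chromen-2-one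
Product: 3 3-iodo-5-methyl-4-[2-(trimethylsilyl)ethoxy]-2H-chromen-2-one
Conditions: Me3SiCH2CH2OH, PPh3, DIAD, THF, 0 °C → rt
Reagents that add atoms: 2-(trimethylsilyl)ethanol, C[Si](C)(C)CCO
Why: Mitsunobu O-alkylation: the 4-hydroxyl is as acidic as a carboxylic acid, so it protonates the betaine and its oxygen displaces the activated primary alcohol, the 4-alkoxycoumarin being the usual product for this class.

Step 3
Reactants: 3 3-iodo-5-methyl-4-[2-(trimethylsilyl)ethoxy]-2H-chromen-2-one; 4 (3S)-3,7-dimethylocta-1,6-diene ((S)-beta-citronellene)
Product: 5 3-[(1E,3S)-3,7-dimethylocta-1,6-dien-1-yl]-5-methyl-4-[2-(trimethylsilyl)ethoxy]-2H-chromen-2-one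
Conditions: Pd(OAc)2 (5 mol %), P(o-tol)3 (10 mol %), Ag2CO3 (1 equiv), 4 (3 equiv), DMF, 70 °C
Reagents that add atoms: none
Why: Heck reaction: zerovalent palladium inserts into the C–I bond, the monosubstituted alkene of 4 inserts at its terminal carbon (the trisubstituted alkene is inert), and beta-hydride elimination toward the coumarin gives the conjugated E-alkene; the silver salt removes iodide and should suppress hydridopalladium re-addition, so the allylic stereocentre is carried over unchanged.

Step 4
Reactants: 5 3-[(1E,3S)-3,7-dimethylocta-1,6-dien-1-yl]-5-methyl-4-[2-(trimethylsilyl)ethoxy]-2H-chromen-2-one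
Product: 6 (4S,5E)-4-methyl-6-{5-methyl-2-oxo-4-[2-(trimethylsilyl)ethoxy]-2H-chromen-3-yl}hex-5-enal
Conditions: O3, CH2Cl2/MeOH, −78 °C, Sudan Red 7B end point; then Me2S, −78 °C → rt
Reagents that add atoms: ozone, [O-][O+]=O
Why: Chemoselective ozonolysis: electrophilic ozone should consume the electron-rich trisubstituted alkene well before the coumarin-conjugated alkene or the push–pull coumarin double bond, with the dye marking the end point; the stereocentre is gamma to the new aldehyde and cannot enolize.

Step 5
Reactants: 7 methyl 2-oxobutanoate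
Product: 8 methyl 3-bromo-2-oxobutanoate (racemic)
Conditions: Br2, cat. HBr, CH2Cl2, 0 °C → rt
Reagents that add atoms: bromine, BrBr
Why: Acid-catalysed alpha-bromination of a ketone through its enol, which can form only toward C3; the new centre is racemic, which does not matter because it becomes sp2.

Step 6
Reactants: 8 methyl 3-bromo-2-oxobutanoate
Product: 10 methyl 2-oxo-3-(triphenyl-λ5-phosphanylidene)butanoate, via phosphonium bromide 9 (not isolated)
Conditions: PPh3, THF, 50 °C; then aq. Na2CO3, CH2Cl2, rt
Reagents that add atoms: triphenylphosphine, c1ccc(cc1)P(c1ccccc1)c1ccccc1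
Why: SN2 quaternization of the phosphine by the activated alpha-bromoketone, then deprotonation of the acidic salt by mild aqueous base, the standard way to acyl-stabilized Wittig reagents.

Step 7
Reactants: 6 (4S,5E)-4-methyl-6-{5-methyl-2-oxo-4-[2-(trimethylsilyl)ethoxy]-2H-chromen-3-yl}hex-5-enal; 10 methyl 2-oxo-3-(triphenyl-λ5-phosphanylidene)butanoate
Product: 11 methyl (3E,7S,8E)-3,7-dimethyl-9-{5-methyl-2-oxo-4-[2-(trimethylsilyl)ethoxy]-2H-chromen-3-yl}-2-oxonona-3,8-dienoate
Conditions: toluene, 80 °C
Reagents that add atoms: none
Why: Wittig olefination: a stabilized alpha-branched ylide reacts slowly but reliably with an unhindered aliphatic aldehyde and gives the E-trisubstituted enone; the coumarin lactone does not react with such an ylide.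

Step 8
Reactants: 11 methyl (3E,7S,8E)-3,7-dimethyl-9-{5-methyl-2-oxo-4-[2-(trimethylsilyl)ethoxy]-2H-chromen-3-yl}-2-oxonona-3,8-dienoate
Product: 12 methyl 2-[(1R,2S,5S,6R,7S)-2,6-dimethyl-7-{5-methyl-2-oxo-4-[2-(trimethylsilyl)ethoxy]-2H-chromen-3-yl}bicyclo[3.2.0]heptan-6-yl]-2-oxoacetate
Conditions: thioxanthone (10 mol %), hν (405 nm LED), degassed CH2Cl2 (0.01 M), rt
Reagents that add atoms: none
Why: Thioxanthone absorbs the 405 nm light and passes its triplet energy to the 3-alkenylcoumarin (or to the 2-oxo-3-enoate, which leads to the same intermediate), and the relaxed alkene triplet attacks the tethered alkene. The cyclopentane closes first, by 5-exo-trig bond formation between C7a and C4a as the three-atom tether dictates, leaving a triplet 1,4-diradical with a coumarin-stabilized centre at C1 and a tertiary alpha-keto centre at C4; after intersystem crossing this diradical closes the cyclobutane by C1–C4 radical recombination. The closest known reaction type is the triplet-sensitized intramolecular [2+2] photocycloaddition of styrenes or enones with tethered alkenes, which gives bicyclo[3.2.0]heptanes. C4a and C7a must be cis because a trans-fused bicyclo[3.2.0]heptane is prohibitively strained, so this pair is set by the ring system itself. Their relation to C7 is decided in the 5-exo step: a chair-like transition state with the C7 methyl pseudo-equatorial puts the methyl trans to C4 and to C1, that is exo on the bicycle, and reversal of the first bond should further drain the more crowded endo diastereomer. C1 and C4 are expected as drawn if the diradical collapses before bond rotation, but their configuration is of no consequence because both centres are reset in step 9. The selectivities needed are straight rather than crossed addition (secured by the tether length), face selectivity relative to C7 (secured by the methyl group) and indifference to which chromophore is excited (secured by the convergence on one diradical), while E/Z isomerization merely recycles 11.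

Step 9
Reactants: 12 methyl 2-[(1R,2S,5S,6R,7S)-2,6-dimethyl-7-{5-methyl-2-oxo-4-[2-(trimethylsilyl)ethoxy]-2H-chromen-3-yl}bicyclo[3.2.0]heptan-6-yl]-2-oxoacetate
Product: 13 methyl (1R,4aS,7S,7aR)-4,7-dimethyl-1-{5-methyl-2-oxo-4-[2-(trimethylsilyl)ethoxy]-2H-chromen-3-yl}-1,4a,5,6,7,7a-hexahydrocyclopenta[c]pyran-3-carboxylate
Conditions: Sc(OTf)3 (10 mol %), 4 Å MS, CH2Cl2, 0 °C → rt
Reagents that add atoms: none
Why: Proposed new method: Sc(OTf)3 should chelate the 1,2-dicarbonyl unit and polarize the strained C1–C4 bond, whose heterolysis gives a C1 cation stabilized by the coumarin enol ether (C3'=C4'–OR) and a scandium enolate of the ketoester; the enolate oxygen then closes the six-membered ring on C1 with release of the cyclobutane strain, least-motion closure and reversible ionization of the new C1–O2 bond both placing the coumarin trans to C7 (1R), and no dienone is yet present for the Lewis acid to cyclize; the closest known reaction types are the Cloke–Wilson rearrangement of acylcyclopropanes to dihydrofurans and the Lewis-acid opening of donor–acceptor cyclobutanes in formal [4+2] annulations.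

Step 10
Reactants: 13 methyl (1R,4aS,7S,7aR)-4,7-dimethyl-1-{5-methyl-2-oxo-4-[2-(trimethylsilyl)ethoxy]-2H-chromen-3-yl}-1,4a,5,6,7,7a-hexahydrocyclopenta[c]pyran-3-carboxylate
Product: 14 (1R,4aS,7S,7aR)-N-methoxy-N,4,7-trimethyl-1-{5-methyl-2-oxo-4-[2-(trimethylsilyl)ethoxy]-2H-chromen-3-yl}-1,4a,5,6,7,7a-hexahydrocyclopenta[c]pyran-3-carboxamide
Conditions: MeNHOMe·HCl (3 equiv), iPrMgCl (6 equiv), THF, −20 → 0 °C
Reagents that add atoms: N,O-dimethylhydroxylamine hydrochloride, CNOC.Cl
Why: Ester aminolysis by the chloromagnesium amide of N,O-dimethylhydroxylamine (Weinreb amide formation): the alpha-oxygen-activated methyl ester should react at low temperature well before the hindered, vinylogous-carbonate-type coumarin lactone.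

Step 11
Reactants: 14 (1R,4aS,7S,7aR)-N-methoxy-N,4,7-trimethyl-1-{5-methyl-2-oxo-4-[2-(trimethylsilyl)ethoxy]-2H-chromen-3-yl}-1,4a,5,6,7,7a-hexahydrocyclopenta[c]pyran-3-carboxamide
Product: 15 3-[(1R,4aS,7S,7aR)-4,7-dimethyl-3-(3-methylbut-2-enoyl)-1,4a,5,6,7,7a-hexahydrocyclopenta[c]pyran-1-yl]-5-methyl-4-[2-(trimethylsilyl)ethoxy]-2H-chromen-2-one
Conditions: Me2C=CHMgBr (2.5 equiv), THF, −40 → 0 °C; cold aq. NH4Cl
Reagents that add atoms: 2-methylprop-1-en-1-ylmagnesium bromide, CC(C)=C[Mg]Br
Why: Weinreb ketone synthesis: the alkenyl Grignard reagent adds once to give a magnesium-chelated tetrahedral adduct that collapses only on work-up, so neither over-addition nor conjugate addition to the dienone can occur; the coumarin carbonyl is deactivated by the 4-alkoxy group and shielded by its C3' substituent.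

Step 12
Reactants: 15 3-[(1R,4aS,7S,7aR)-4,7-dimethyl-3-(3-methylbut-2-enoyl)-1,4a,5,6,7,7a-hexahydrocyclopenta[c]pyran-1-yl]-5-methyl-4-[2-(trimethylsilyl)ethoxy]-2H-chromen-2-one
Product: 16 4-hydroxy-5-methyl-3-[(1R,4aS,7S,7aR)-4,7-dimethyl-3-(3-methylbut-2-enoyl)-1,4a,5,6,7,7a-hexahydrocyclopenta[c]pyran-1-yl]-2H-chromen-2-one
Conditions: TBAF (1.5 equiv), THF, 0 °C; then pH 3 NaH2PO4/H3PO4 buffer
Reagents that add atoms: none
Why: Fluoride-induced beta-elimination of a 2-(trimethylsilyl)ethyl group: attack at silicon expels ethylene and the 4-coumarinolate, a leaving group as good as a carboxylate, so the cleavage should run at 0 °C as it does for the corresponding esters, with no acid, Lewis acid or soft nucleophile near the dienone; mild acidification returns the free hydroxycoumarin.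

Compound list

1 | 4-hydroxy-5-methyl-2H-chromen-2-one | Cc1cccc2oc(=O)cc(O)c12 | starting material
2 | 4-hydroxy-3-iodo-5-methyl-2H-chromen-2-one | Cc1cccc2oc(=O)c(I)c(O)c12 | intermediate
3 | 3-iodo-5-methyl-4-[2-(trimethylsilyl)ethoxy]-2H-chromen-2-one | Cc1cccc2oc(=O)c(I)c(OCC[Si](C)(C)C)c12 | intermediate
4 | (3S)-3,7-dimethylocta-1,6-diene ((S)-beta-citronellene) | C=C[C@@H](C)CCC=C(C)C | starting material
5 | 3-[(1E,3S)-3,7-dimethylocta-1,6-dien-1-yl]-5-methyl-4-[2-(trimethylsilyl)ethoxy]-2H-chromen-2-one | CC(C)=CCC[C@H](C)/C=C/c1c(OCC[Si](C)(C)C)c2c(C)cccc2oc1=O | intermediate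
6 | (4S,5E)-4-methyl-6-{5-methyl-2-oxo-4-[2-(trimethylsilyl)ethoxy]-2H-chromen-3-yl}hex-5-enal | O=CCC[C@H](C)/C=C/c1c(OCC[Si](C)(C)C)c2c(C)cccc2oc1=O | intermediate
7 | methyl 2-oxobutanoate | CCC(=O)C(=O)OC | starting material
8 | methyl 3-bromo-2-oxobutanoate (racemic) | CC(Br)C(=O)C(=O)OC | intermediate
9 | (4-methoxy-3,4-dioxobutan-2-yl)triphenylphosphonium bromide | COC(=O)C(=O)C(C)[P+](c1ccccc1)(c1ccccc1)c1ccccc1.[Br-] | intermediate (not isolated)
10 | methyl 2-oxo-3-(triphenyl-λ5-phosphanylidene)butanoate | COC(=O)C(=O)C(C)=P(c1ccccc1)(c1ccccc1)c1ccccc1 | intermediate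
11 | methyl (3E,7S,8E)-3,7-dimethyl-9-{5-methyl-2-oxo-4-[2-(trimethylsilyl)ethoxy]-2H-chromen-3-yl}-2-oxonona-3,8-dienoate | COC(=O)C(=O)/C(C)=C/CC[C@H](C)/C=C/c1c(OCC[Si](C)(C)C)c2c(C)cccc2oc1=O | intermediate
12 | methyl 2-[(1R,2S,5S,6R,7S)-2,6-dimethyl-7-{5-methyl-2-oxo-4-[2-(trimethylsilyl)ethoxy]-2H-chromen-3-yl}bicyclo[3.2.0]heptan-6-yl]-2-oxoacetate | COC(=O)C(=O)[C@]1(C)[C@H]2CC[C@H](C)[C@H]2[C@@H]1c1c(OCC[Si](C)(C)C)c2c(C)cccc2oc1=O | intermediate
13 | methyl (1R,4aS,7S,7aR)-4,7-dimethyl-1-{5-methyl-2-oxo-4-[2-(trimethylsilyl)ethoxy]-2H-chromen-3-yl}-1,4a,5,6,7,7a-hexahydrocyclopenta[c]pyran-3-carboxylate | COC(=O)C1=C(C)[C@H]2CC[C@H](C)[C@H]2[C@H](c2c(OCC[Si](C)(C)C)c3c(C)cccc3oc2=O)O1 | intermediate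
14 | (1R,4aS,7S,7aR)-N-methoxy-N,4,7-trimethyl-1-{5-methyl-2-oxo-4-[2-(trimethylsilyl)ethoxy]-2H-chromen-3-yl}-1,4a,5,6,7,7a-hexahydrocyclopenta[c]pyran-3-carboxamide | CON(C)C(=O)C1=C(C)[C@H]2CC[C@H](C)[C@H]2[C@H](c2c(OCC[Si](C)(C)C)c3c(C)cccc3oc2=O)O1 | intermediate
15 | 3-[(1R,4aS,7S,7aR)-4,7-dimethyl-3-(3-methylbut-2-enoyl)-1,4a,5,6,7,7a-hexahydrocyclopenta[c]pyran-1-yl]-5-methyl-4-[2-(trimethylsilyl)ethoxy]-2H-chromen-2-one | CC(C)=CC(=O)C1=C(C)[C@H]2CC[C@H](C)[C@H]2[C@H](c2c(OCC[Si](C)(C)C)c3c(C)cccc3oc2=O)O1 | intermediate
16 | 4-hydroxy-5-methyl-3-[(1R,4aS,7S,7aR)-4,7-dimethyl-3-(3-methylbut-2-enoyl)-1,4a,5,6,7,7a-hexahydrocyclopenta[c]pyran-1-yl]-2H-chromen-2-one | CC(C)=CC(=O)C1=C(C)[C@H]2CC[C@H](C)[C@H]2[C@H](c2c(O)c3c(C)cccc3oc2=O)O1 | target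

Total step count: 12. Longest linear sequence: 10 steps (steps 1, 2, 3, 4, 7, 8, 9, 10, 11, 12, from 1).

Steps least certain to work

Step 9 (carries the new-method label). What may go wrong: the cation at C1 may lose the C7a proton instead of being captured by the enolate oxygen, the silylethyl group may be lost under the Lewis acid, or the single ketoester acceptor may not ionize the bond at all. Fallback in known chemistry: set out from 11 and bypass the cyclobutane by a Lewis-acid-catalysed intramolecular inverse-electron-demand oxa-Diels–Alder reaction (Eu(fod)3 or Cu(OTf)2, toluene or CH2Cl2, rt to 60 °C). The 2-oxo-3-enoate is the 1-oxadiene (O2=C3–C4=C4a) and the alkenylcoumarin C7a=C1 is the dienophile, so C4a–C7a and C1–O2 form in one step. A three-atom tether should give the cis-fused product and the E-alkene the trans C1/C7a relation. The route is rejoined at 13 and no new compound is made.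

Step 8 (key step). What may go wrong: insufficient discrimination between the two alkene faces relative to C7, or diversion of the excited ketoester into hydrogen abstraction, photodeconjugation or oxetane formation. Fallback that removes the second chromophore: from 11, Luche reduction (NaBH4, CeCl3·7H2O, MeOH, −78 °C) of the keto group gives methyl (3E,7S,8E)-2-hydroxy-3,7-dimethyl-9-{5-methyl-2-oxo-4-[2-(trimethylsilyl)ethoxy]-2H-chromen-3-yl}nona-3,8-dienoate F1. The same sensitized cycloaddition, now onto a photochemically inert trisubstituted alkene, gives methyl 2-[(1R,2S,5S,6R,7S)-2,6-dimethyl-7-{5-methyl-2-oxo-4-[2-(trimethylsilyl)ethoxy]-2H-chromen-3-yl}bicyclo[3.2.0]heptan-6-yl]-2-hydroxyacetate F2. Dess–Martin oxidation of the carbinol returns to the route at 12.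

Step 3. What may go wrong: beta-hydride elimination toward the stereocentre, or hydridopalladium re-addition, with alkene migration and erosion of the allylic configuration; slow coupling at the hindered iodide. Fallback that forms the alkene by metathesis, with no palladium hydride near the stereocentre:
- From 3, Stille vinylation (tributyl(vinyl)stannane, Pd(PPh3)4, toluene, 90 °C) gives 3-ethenyl-5-methyl-4-[2-(trimethylsilyl)ethoxy]-2H-chromen-2-one F3.
- From 4, selective ozonolysis of the trisubstituted alkene gives (4S)-4-methylhex-5-enal F4.
- Wittig reaction of F4 with 10 gives methyl (3E,7S)-3,7-dimethyl-2-oxonona-3,8-dienoate F5.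
- Cross-metathesis of F3 with F5 (second-generation Hoveyda–Grubbs catalyst, CH2Cl2, 40 °C) should give the E-alkene and rejoins the route at 11, passing over 5 and 6.

Step 2. What may go wrong: alkylation at the lactone carbonyl oxygen (chromone-type regioisomer) or low conversion, because O-4 lies between the iodine and the peri methyl group. Fallback with reversed polarity: from 2, POCl3 (BnEt3NCl, MeCN, reflux) gives 4-chloro-3-iodo-5-methyl-2H-chromen-2-one F6. Addition–elimination with sodium 2-(trimethylsilyl)ethoxide (from the alcohol and NaH, THF, 0 °C) then places the alkoxy group at C4' only and rejoins the route at 3.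

Step 4. What may go wrong: over-oxidation, meaning cleavage of the coumarin-conjugated alkene once the trisubstituted alkene is consumed. Fallback through a more discriminating oxidant: from 5, mCPBA (NaHCO3, CH2Cl2, 0 °C) epoxidizes only the electron-rich alkene to 3-[(1E,3S)-5-(3,3-dimethyloxiran-2-yl)-3-methylpent-1-en-1-yl]-5-methyl-4-[2-(trimethylsilyl)ethoxy]-2H-chromen-2-one F7. HIO4·2H2O (THF/Et2O, 0 °C) cleaves the epoxide and rejoins the route at 6.

Step 12. What may go wrong: the liberated coumarinolate may open the C1–O2 bond by expelling the diketone enolate, with epimerization at C1 or loss of the C7a proton, and basic fluoride may isomerize the dienone. Fallback that deprotects before the ketone exists: from 14, TBAF (THF, 0 °C) gives (1R,4aS,7S,7aR)-1-(4-hydroxy-5-methyl-2-oxo-2H-chromen-3-yl)-N-methoxy-N,4,7-trimethyl-1,4a,5,6,7,7a-hexahydrocyclopenta[c]pyran-3-carboxamide F8. Excess Me2C=CHMgBr (the first equivalent forms the magnesium coumarinolate, which also shields the lactone) then adds to the amide, and buffered work-up rejoins the route at 16.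

Further compounds

F0 | step 9 | none | none
F1 | step 8 | methyl (3E,7S,8E)-2-hydroxy-3,7-dimethyl-9-{5-methyl-2-oxo-4-[2-(trimethylsilyl)ethoxy]-2H-chromen-3-yl}nona-3,8-dienoate (both C2 epimers) | COC(=O)C(O)/C(C)=C/CC[C@H](C)/C=C/c1c(OCC[Si](C)(C)C)c2c(C)cccc2oc1=O
F2 | step 8 | methyl 2-[(1R,2S,5S,6R,7S)-2,6-dimethyl-7-{5-methyl-2-oxo-4-[2-(trimethylsilyl)ethoxy]-2H-chromen-3-yl}bicyclo[3.2.0]heptan-6-yl]-2-hydroxyacetate (both carbinol epimers) | COC(=O)C(O)[C@]1(C)[C@H]2CC[C@H](C)[C@H]2[C@@H]1c1c(OCC[Si](C)(C)C)c2c(C)cccc2oc1=O
F3 | step 3 | 3-ethenyl-5-methyl-4-[2-(trimethylsilyl)ethoxy]-2H-chromen-2-one | C=Cc1c(OCC[Si](C)(C)C)c2c(C)cccc2oc1=O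
F4 | step 3 | (4S)-4-methylhex-5-enal | C=C[C@@H](C)CCC=O
F5 | step 3 | methyl (3E,7S)-3,7-dimethyl-2-oxonona-3,8-dienoate | COC(=O)C(=O)/C(C)=C/CC[C@H](C)C=C
F6 | step 2 | 4-chloro-3-iodo-5-methyl-2H-chromen-2-one | Cc1cccc2oc(=O)c(I)c(Cl)c12
F7 | step 4 | 3-[(1E,3S)-5-(3,3-dimethyloxiran-2-yl)-3-methylpent-1-en-1-yl]-5-methyl-4-[2-(trimethylsilyl)ethoxy]-2H-chromen-2-one (both epoxide epimers) | CC1(C)OC1CC[C@H](C)/C=C/c1c(OCC[Si](C)(C)C)c2c(C)cccc2oc1=O
F8 | step 12 | (1R,4aS,7S,7aR)-1-(4-hydroxy-5-methyl-2-oxo-2H-chromen-3-yl)-N-methoxy-N,4,7-trimethyl-1,4a,5,6,7,7a-hexahydrocyclopenta[c]pyran-3-carboxamide | CON(C)C(=O)C1=C(C)[C@H]2CC[C@H](C)[C@H]2[C@H](c2c(O)c3c(C)cccc3oc2=O)O1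
A1 | alternative 1 | 4-methoxy-5-methyl-2-oxo-2H-chromene-3-carbaldehyde | COc1c(C=O)c(=O)oc2cccc(C)c12
A2 | alternative 1 | trimethyl({(5E)-2-methyl-6-[(3S)-3-methylcyclopent-1-en-1-yl]hept-5-en-3-yn-2-yl}oxy)silane | C[Si](C)(C)OC(C)(C)C#C/C=C(C)/C1=C[C@@H](C)CC1
A3 | alternative 1 | 3-{(1R,3S,7S,7aR)-4,7-dimethyl-3-[3-methyl-3-(trimethylsilyloxy)but-1-yn-1-yl]-1,3,5,6,7,7a-hexahydrocyclopenta[c]pyran-1-yl}-4-methoxy-5-methyl-2H-chromen-2-one | C[Si](C)(C)OC(C)(C)C#C[C@@H]1O[C@@H](c2c(OC)c3c(C)cccc3oc2=O)[C@@H]2[C@@H](C)CCC2=C1C
A4 | alternative 2 | (1R,4aS,7S,7aR)-1-(4-methoxy-5-methyl-2-oxo-2H-chromen-3-yl)-4,7-dimethyl-1,4a,5,6,7,7a-hexahydrocyclopenta[c]pyran-3-yl trifluoromethanesulfonate | O=S(=O)(OC1=C(C)[C@H]2CC[C@H](C)[C@H]2[C@H](c2c(OC)c3c(C)cccc3oc2=O)O1)C(F)(F)F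
A5 | alternative 2 | carbon monoxide | [C-]#[O+]
A6 | alternative 2 | tributyl(2-methylprop-1-en-1-yl)stannane | CCCC[Sn](CCCC)(CCCC)C=C(C)C
A7 | alternative 2 | 3-[(1R,4aS,7S,7aR)-4,7-dimethyl-3-(3-methylbut-2-enoyl)-1,4a,5,6,7,7a-hexahydrocyclopenta[c]pyran-1-yl]-4-methoxy-5-methyl-2H-chromen-2-one | CC(C)=CC(=O)C1=C(C)[C@H]2CC[C@H](C)[C@H]2[C@H](c2c(OC)c3c(C)cccc3oc2=O)O1
A8 | alternative 2 | (1R,4aS,7S,7aR)-1-(4-methoxy-5-methyl-2-oxo-2H-chromen-3-yl)-4,7-dimethyl-4,4a,5,6,7,7a-hexahydrocyclopenta[c]pyran-3(1H)-one (both C4 epimers) | O=C1C(C)[C@H]2CC[C@H](C)[C@H]2[C@H](c2c(OC)c3c(C)cccc3oc2=O)O1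
A9 | alternative 3 | 4-methoxy-5-methyl-3-[(1E,3S)-3-methyloct-1-en-6-yn-1-yl]-2H-chromen-2-one | CC#CCC[C@H](C)/C=C/c1c(OC)c2c(C)cccc2oc1=O
A10 | alternative 3 | 3-[(1R,6S,6aS)-3,6-dimethyl-2-oxo-1,2,4,5,6,6a-hexahydropentalen-1-yl]-4-methoxy-5-methyl-2H-chromen-2-one | CC1=C2CC[C@H](C)[C@H]2[C@H](c2c(OC)c3c(C)cccc3oc2=O)C1=O
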